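The product comes out of a chain, and I count how many lifetimes of the substrate that chain fits into the run.

substrate 0.12 M; coupling partner 0.600 M; scavenger 0.120 M (fed, over 8.0 h); initiator 0.84 mM; time 3.0 d; the fed solution adds 0.50 times the starting volume

- part of the substrate that has reacted at 3.0 d
- share of the unused coupling partner that is free and not bound as idle adduct, at 3.0 d

- percentages count the substrate that a species holds: one ended chains A counts as two
- released group is meant together with its idle adduct
- for a step with 2 of a species take k times the square, and two of it per event
- every charge counts on the volume at the start, and the solution that is fed holds the whole dose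
- run time (flask): 3.0 d

    substrate + initiating radical → capped initiator + first chain carrier (k1 = 1.8 × 10⁵ /M/s)
    2 first chain carrier → ended chains A (k2 = 8.4 × 10⁶ /M/s)
    initiator → 2 initiating radical (k3 = 9.2 × 10⁻⁵ /min)
    coupling partner + released group ⇌ idle adduct, settled at all times (K4 = 3.7 /M)
    2 second chain carrier → ended chains B (k5 = 2 × 10⁸ /M/s)
    substrate + second chain carrier → released group + first chain carrier (k6 = 3.7 × 10⁵ /M/min)
    scavenger + released group → scavenged by-product (k7 = 0.46 /M/min)
    coupling partner + first chain carrier ⇌ product + second chain carrier (K8 = 0.076, k8 = 1.3 × 10⁵ /M/min)

I let chains end in pairs of the second chain carrier, because its ending constant is larger than that of the first chain carrier. Radicals from the initiator then balance those endings. The feed lasts 8.0 h of 3.0 d, so I spread the initiator over the final volume: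

[second chain carrier], reckoned with the whole initiator charge on the final volume = √(9.2 × 10⁻⁵ /min × 0.560 mM / 2 × 10⁸ /M/s) = 2.07 × 10⁻⁹ M

The initiator has a half-life of 5.23 d. In my reckoning the carrier follows the square root of what remains, which gives 1.70 × 10⁻⁹ M for the end. Against this carrier the substrate falls pseudo-first-order, with constant 3.7 × 10⁵ /M/min. Summed over the run:

n = 3.00

This n, the turnover count, is the number of substrate lifetimes in the run, and the reacted part follows from it:

c = 95.0%

Now the settings, by hand. The initiator enters n by its square root. Substrate and coupling partner do not enter it, so I expect c to stay put when either moves. Nor does the scavenger enter n. Its charge matches the substrate's, so I take the two as close, and the released group then balances near 0.00137 M. With 3.7 /M that gives: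

fr = 99.5%

The forecast puts c at 93%, lower than my figure, and fr at 99.6%. It takes the rate of the chain as “set by initiator supply against termination of the second carrier”.

The simulation gives 93.7% and 99.7%. Moved one at a time, the settings shift c in this order: initiator (2.4 points), then substrate (1.4 points), then coupling partner (1.3 points), then scavenger (under 0.05 points).

At 0.565 d in the flask, the second chain carrier uses substrate 310 times as fast as the initiating radical does. The substrate left in the flask reads as 2.76 lifetimes, fewer than my 3.00. For the neighbour flask with 5.0 × 10⁻⁴ M of initiator, the square root turns n into 2.32, and that flask ends with 11.6% of its substrate, which reads as 2.15 lifetimes.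

The rate constants are assumed, and the outcome is calculated.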